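Ring A carries its propanoyl group on C1, flanked by the oxygenated carbons C2 and C6, so the C1 ketone and the C2 hydroxyl are a vicinal pair that one molecule of propionic acid can deliver across an aryne. The route therefore disconnects the C1–C(acyl) and C2–O bonds together: fluoride unmasks the C1≡C2 aryne from an ortho-silyl triflate, propionate adds at C2 and the acyl group shifts to C1. The precursor is the fully assembled skeleton: ring A with triethylsilyl at C1, triflate at C2 and a benzyl ether at C6, already joined through the C5 methylene to ring B, whose two acidic enols are capped as methyl ethers.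

Key step: step 10

Remark on numbering: ring A is C1 (propanoyl carbon), C2 (OH, next to C3–H), C3 (H), C4 (OMe), C5 (CH2 bridge), C6 (OH). Ring B is C1' (C=O) between C2' (acetyl) and C6' (bridge carbon), with the C3' and C5' oxygens flanking C4' (gem-dimethyl). The target has no stereocentre and no stereogenic double bond.

Remark on the precursor design: the silyl group at C1 is triethylsilyl, because it is first carried as a robust O-silyl ether and then moved from oxygen to carbon; it is lost in the key step. The benzyl ether is installed before the silyl triflate exists, since a free C6 phenol beside a C1 silyl group and a C2 triflate would start base-induced silyl migration and premature aryne formation. The aryne-precursor array is finished on a ring A aldehyde before ring B is attached, because making it needs butyllithium.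

Assumption: ring B enols and enol ethers are written in the 3',5'-dioxygenated cross-conjugated form of the target; positional isomers of the enol ethers would give the same product on hydrolysis.

Step 1
Reactants: 1 5-methoxybenzene-1,3-diol
Product: 2 2-iodo-5-methoxybenzene-1,3-diol
Conditions: I2 (1.0 equiv), NaHCO3, H2O, 0 °C to rt
Reagents that add atoms: iodine, II
Why: Electrophilic aromatic iodination of a resorcinol in aqueous bicarbonate is kinetically directed to the carbon between the two hydroxyl groups, which in 1 is also para to the methoxy group, and the non-acidic medium prevents migration of the iodine.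

Step 2
Reactants: 2 2-iodo-5-methoxybenzene-1,3-diol
Product: 3 2,4-dihydroxy-3-iodo-6-methoxybenzaldehyde
Conditions: MgCl2, Et3N, (CH2O)n, MeCN, reflux; then 1 M HCl
Reagents that add atoms: paraformaldehyde (as formaldehyde), C=O
Why: Magnesium-mediated ortho-formylation of phenols (Casnati–Skattebøl reaction) delivers formaldehyde only ortho to a phenoxide and the two open ortho carbons of 2 are equivalent by symmetry, so one aldehyde should form, the benzylic alkoxide being oxidised by a second formaldehyde.

Step 3
Reactants: 3 2,4-dihydroxy-3-iodo-6-methoxybenzaldehyde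
Product: 4 2-hydroxy-3-iodo-6-methoxy-4-[(triethylsilyl)oxy]benzaldehyde
Conditions: Et3SiCl (1.05 equiv), imidazole, CH2Cl2, −20 to 0 °C
Reagents that add atoms: chlorotriethylsilane, CC[Si](Cl)(CC)CC
Why: Selective O-silylation, because the 4-OH para to the formyl group is free and the more acidic, whereas the 2-OH is tied up in a hydrogen bond to the aldehyde and flanked on both sides, so one equivalent of silyl chloride should go to the 4-oxygen.

Step 4
Reactants: 4 2-hydroxy-3-iodo-6-methoxy-4-[(triethylsilyl)oxy]benzaldehyde
Product: 5 2-(benzyloxy)-3-iodo-6-methoxy-4-[(triethylsilyl)oxy]benzaldehyde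
Conditions: BnOH, PPh3, DIAD, THF, 0 °C to rt
Reagents that add atoms: benzyl alcohol, OCc1ccccc1
Why: Mitsunobu etherification alkylates the remaining chelated phenol under neutral conditions that leave the base-labile aryl silyl ether and the aryl iodide untouched.

Step 5
Reactants: 5 2-(benzyloxy)-3-iodo-6-methoxy-4-[(triethylsilyl)oxy]benzaldehyde
Product: 6 {[3-(benzyloxy)-4-(dimethoxymethyl)-2-iodo-5-methoxyphenyl]oxy}triethylsilane
Conditions: MeOSiMe3, TMSOTf (5 mol%), CH2Cl2, −78 °C; then pyridine
Reagents that add atoms: methoxytrimethylsilane, CO[Si](C)(C)C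
Why: Aprotic acetalisation with an alkoxysilane and catalytic silyl triflate (Noyori conditions) masks the aldehyde against butyllithium without the protic acid that would cleave the aryl triethylsilyl ether.

Step 6
Reactants: 6 {[3-(benzyloxy)-4-(dimethoxymethyl)-2-iodo-5-methoxyphenyl]oxy}triethylsilane
Product: 10 3-(benzyloxy)-4-formyl-5-methoxy-2-(triethylsilyl)phenyl trifluoromethanesulfonate, via C1 aryllithium 7 (not isolated), via lithium 2-silylphenolate 8 (not isolated), via triflate dimethyl acetal 9 (not isolated)
Conditions: n-BuLi, THF, −78 to −40 °C; PhNTf2, −78 °C to rt; then 1 M HCl, THF, rt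
Reagents that add atoms: N-phenylbis(trifluoromethanesulfonimide), O=S(=O)(N(c1ccccc1)S(=O)(=O)C(F)(F)F)C(F)(F)F; water, O
Why: Iodine–lithium exchange at C1 is followed by a 1,3 O-to-C silyl shift (retro-Brook rearrangement) that puts silicon on C1 and frees the C2 phenoxide for O-triflation, the standard way to ortho-silylaryl triflates from ortho-halophenol silyl ethers, and dilute acid then hydrolyses the dimethyl acetal.

Step 7
Reactants: 11 1-(2,4,6-trihydroxyphenyl)ethan-1-one (2,4,6-trihydroxyacetophenone)
Product: 13 2-acetyl-3,5-dihydroxy-4,4-dimethylcyclohexa-2,5-dien-1-one (acetylfilicinic acid), via monomethyl phloroacetophenone 12 (not isolated)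
Conditions: MeI (2.2 equiv), NaOMe, MeOH, 0 °C to rt
Reagents that add atoms: iodomethane, CI
Why: Dearomatising geminal C-methylation of an acylphloroglucinol under methoxide, a known route to acylfilicinic acids in which the second methyl group enters the already methylated carbon of the phenoxide to give the stable enolised triketone, separable from under- and over-methylated material.

Step 8
Reactants: 10 3-(benzyloxy)-4-formyl-5-methoxy-2-(triethylsilyl)phenyl trifluoromethanesulfonate; 13 acetylfilicinic acid
Product: 15 3-(benzyloxy)-4-[(5-acetyl-2,4-dihydroxy-3,3-dimethyl-6-oxocyclohexa-1,4-dien-1-yl)methyl]-5-methoxy-2-(triethylsilyl)phenyl trifluoromethanesulfonate, via arylidene triketone 14 (not isolated)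
Conditions: Hantzsch ester (1.1 equiv), L-proline (20 mol%), CH2Cl2, rt to 40 °C
Reagents that add atoms: none
Why: Proline-catalysed three-component reductive alkylation, in which Knoevenagel condensation of the aldehyde with the only ring C–H of the triketone (C6') gives an arylidene that is reduced at once by conjugate hydride transfer from the Hantzsch ester, so the bridge forms by C-alkylation only and the silyl triflate sees neither fluoride nor strong base.

Step 9
Reactants: 15 3-(benzyloxy)-4-[(5-acetyl-2,4-dihydroxy-3,3-dimethyl-6-oxocyclohexa-1,4-dien-1-yl)methyl]-5-methoxy-2-(triethylsilyl)phenyl trifluoromethanesulfonate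
Product: 16 3-(benzyloxy)-4-[(5-acetyl-2,4-dimethoxy-3,3-dimethyl-6-oxocyclohexa-1,4-dien-1-yl)methyl]-5-methoxy-2-(triethylsilyl)phenyl trifluoromethanesulfonate
Conditions: TMSCHN2, PhMe/MeOH, 0 °C to rt
Reagents that add atoms: trimethylsilyldiazomethane, C[Si](C)(C)C=[N+]=[N-]
Why: O-Methylation of strongly acidic enols by a diazoalkane, in which only the two vinylogous acid hydroxyls of ring B can protonate the reagent (no phenol is free) and O-methylation of the enol form shown gives the cross-conjugated bis(vinylogous ester) with no acidic proton left.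

Step 10
Reactants: 16 3-(benzyloxy)-4-[(5-acetyl-2,4-dimethoxy-3,3-dimethyl-6-oxocyclohexa-1,4-dien-1-yl)methyl]-5-methoxy-2-(triethylsilyl)phenyl trifluoromethanesulfonate; 17 propanoic acid
Product: 19 2-acetyl-6-{[2-(benzyloxy)-4-hydroxy-6-methoxy-3-propanoylphenyl]methyl}-3,5-dimethoxy-4,4-dimethylcyclohexa-2,5-dien-1-one, via C1–C2 aryne 18 (not isolated)
Conditions: EtCO2H (1.5 equiv), CsF (5 equiv), THF, 125 °C, sealed tube
Reagents that add atoms: none
Why: Fluoride attacks the triethylsilyl group at C1 and triflate leaves from C2 to give the C1≡C2 aryne 18; propionate (from the acid and CsF) adds through oxygen at C2, the C1 aryl anion attacks the neighbouring ester carbonyl through a four-membered benzoxetene alkoxide, and ring opening gives the C1 ketone and the C2 phenoxide, so the C2–O and C1–C(acyl) bonds form in one operation. This is the known fluoride-triggered insertion of arynes into the C–O bond of carboxylic acids, which gives ortho-hydroxyaryl ketones when run hot in THF, where the aryl anion is not intercepted by a proton. No ring is closed and no stereocentre is formed. The selectivity needed is regiochemical, oxygen at C2 and not at C1, and the C6 benzyloxy group secures it: its inductive pull and the resulting aryne distortion make C2, the carbon remote from it, the electrophilic end and place the developing anion at C1 beside the C–O bond, and C2 is also the less hindered end next to C3–H. Acyl transfer must also outrun protonation of the C1 anion, which is why ring B carries no acidic enol, the C6 oxygen is benzylated and only a small excess of acid is used. The vinylogous esters, the benzyl ether and the C4 methoxy group should be inert to CsF.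

Step 11
Reactants: 19 2-acetyl-6-{[2-(benzyloxy)-4-hydroxy-6-methoxy-3-propanoylphenyl]methyl}-3,5-dimethoxy-4,4-dimethylcyclohexa-2,5-dien-1-one
Product: 20 2-acetyl-6-{[2-(benzyloxy)-4-hydroxy-6-methoxy-3-propanoylphenyl]methyl}-3,5-dihydroxy-4,4-dimethylcyclohexa-2,5-dien-1-one
Conditions: 2 M HCl, THF, 60 °C
Reagents that add atoms: water, O
Why: Acid hydrolysis of vinylogous esters by conjugate addition of water and loss of methanol regenerates the enolised triketone, while the benzyl ether keeps the C6 oxygen from closing onto ring B.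

Step 12
Reactants: 20 2-acetyl-6-{[2-(benzyloxy)-4-hydroxy-6-methoxy-3-propanoylphenyl]methyl}-3,5-dihydroxy-4,4-dimethylcyclohexa-2,5-dien-1-one
Product: 21 2-acetyl-6-[(2,4-dihydroxy-6-methoxy-3-propanoylphenyl)methyl]-3,5-dihydroxy-4,4-dimethylcyclohexa-2,5-dien-1-one (target)
Conditions: H2 (1 atm), Pd/C, EtOAc, rt
Reagents that add atoms: none
Why: Hydrogenolysis of the benzyl aryl ether over palladium on carbon under neutral conditions frees the C6 phenol without touching the hydrogen-bonded aryl ketone or the enolised triketone.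

Compound list
1 | 5-methoxybenzene-1,3-diol (5-methoxyresorcinol) | COc1cc(O)cc(O)c1 | starting material
2 | 2-iodo-5-methoxybenzene-1,3-diol | COc1cc(O)c(I)c(O)c1 | intermediate
3 | 2,4-dihydroxy-3-iodo-6-methoxybenzaldehyde | COc1cc(O)c(I)c(O)c1C=O | intermediate
4 | 2-hydroxy-3-iodo-6-methoxy-4-[(triethylsilyl)oxy]benzaldehyde | COc1cc(O[Si](CC)(CC)CC)c(I)c(O)c1C=O | intermediate
5 | 2-(benzyloxy)-3-iodo-6-methoxy-4-[(triethylsilyl)oxy]benzaldehyde | COc1cc(O[Si](CC)(CC)CC)c(I)c(OCc2ccccc2)c1C=O | intermediate
6 | {[3-(benzyloxy)-4-(dimethoxymethyl)-2-iodo-5-methoxyphenyl]oxy}triethylsilane | COc1cc(O[Si](CC)(CC)CC)c(I)c(OCc2ccccc2)c1C(OC)OC | intermediate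
7 | {2-(benzyloxy)-3-(dimethoxymethyl)-4-methoxy-6-[(triethylsilyl)oxy]phenyl}lithium (C1 aryllithium) | COc1cc(O[Si](CC)(CC)CC)c([Li])c(OCc2ccccc2)c1C(OC)OC | intermediate
8 | lithium 3-(benzyloxy)-4-(dimethoxymethyl)-5-methoxy-2-(triethylsilyl)phenolate | COc1cc([O-])c([Si](CC)(CC)CC)c(OCc2ccccc2)c1C(OC)OC.[Li+] | intermediate
9 | 3-(benzyloxy)-4-(dimethoxymethyl)-5-methoxy-2-(triethylsilyl)phenyl trifluoromethanesulfonate | COc1cc(OS(=O)(=O)C(F)(F)F)c([Si](CC)(CC)CC)c(OCc2ccccc2)c1C(OC)OC | intermediate
10 | 3-(benzyloxy)-4-formyl-5-methoxy-2-(triethylsilyl)phenyl trifluoromethanesulfonate | COc1cc(OS(=O)(=O)C(F)(F)F)c([Si](CC)(CC)CC)c(OCc2ccccc2)c1C=O | intermediate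
11 | 1-(2,4,6-trihydroxyphenyl)ethan-1-one (2,4,6-trihydroxyacetophenone) | CC(=O)c1c(O)cc(O)cc1O | starting material
12 | 1-(2,4,6-trihydroxy-3-methylphenyl)ethan-1-one | CC(=O)c1c(O)cc(O)c(C)c1O | intermediate
13 | 2-acetyl-3,5-dihydroxy-4,4-dimethylcyclohexa-2,5-dien-1-one (acetylfilicinic acid) | CC(=O)C1=C(O)C(C)(C)C(O)=CC1=O | intermediate
14 | 3-(benzyloxy)-4-[(3-acetyl-4-hydroxy-5,5-dimethyl-2,6-dioxocyclohex-3-en-1-ylidene)methyl]-5-methoxy-2-(triethylsilyl)phenyl trifluoromethanesulfonate (alkene geometry not defined, removed on reduction) | CC(=O)C1=C(O)C(C)(C)C(=O)C(=Cc2c(OC)cc(OS(=O)(=O)C(F)(F)F)c([Si](CC)(CC)CC)c2OCc3ccccc3)C1=O | intermediate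
15 | 3-(benzyloxy)-4-[(5-acetyl-2,4-dihydroxy-3,3-dimethyl-6-oxocyclohexa-1,4-dien-1-yl)methyl]-5-methoxy-2-(triethylsilyl)phenyl trifluoromethanesulfonate | CC(=O)C1=C(O)C(C)(C)C(O)=C(Cc2c(OC)cc(OS(=O)(=O)C(F)(F)F)c([Si](CC)(CC)CC)c2OCc3ccccc3)C1=O | intermediate
16 | 3-(benzyloxy)-4-[(5-acetyl-2,4-dimethoxy-3,3-dimethyl-6-oxocyclohexa-1,4-dien-1-yl)methyl]-5-methoxy-2-(triethylsilyl)phenyl trifluoromethanesulfonate | CC(=O)C1=C(OC)C(C)(C)C(OC)=C(Cc2c(OC)cc(OS(=O)(=O)C(F)(F)F)c([Si](CC)(CC)CC)c2OCc3ccccc3)C1=O | intermediate
17 | propanoic acid | CCC(=O)O | starting material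
18 | 2-acetyl-6-{[2-(benzyloxy)-6-methoxy-3,4-didehydrophenyl]methyl}-3,5-dimethoxy-4,4-dimethylcyclohexa-2,5-dien-1-one (C1–C2 aryne) | COC1=CC#CC(OCc2ccccc2)=C1CC1=C(OC)C(C)(C)C(OC)=C(C(C)=O)C1=O | intermediate
19 | 2-acetyl-6-{[2-(benzyloxy)-4-hydroxy-6-methoxy-3-propanoylphenyl]methyl}-3,5-dimethoxy-4,4-dimethylcyclohexa-2,5-dien-1-one | CCC(=O)c1c(O)cc(OC)c(CC2=C(OC)C(C)(C)C(OC)=C(C(C)=O)C2=O)c1OCc1ccccc1 | intermediate
20 | 2-acetyl-6-{[2-(benzyloxy)-4-hydroxy-6-methoxy-3-propanoylphenyl]methyl}-3,5-dihydroxy-4,4-dimethylcyclohexa-2,5-dien-1-one | CCC(=O)c1c(O)cc(OC)c(CC2=C(O)C(C)(C)C(O)=C(C(C)=O)C2=O)c1OCc1ccccc1 | intermediate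
21 | 2-acetyl-6-[(2,4-dihydroxy-6-methoxy-3-propanoylphenyl)methyl]-3,5-dihydroxy-4,4-dimethylcyclohexa-2,5-dien-1-one | CCC(=O)c1c(O)cc(OC)c(CC2=C(O)C(C)(C)C(O)=C(C(C)=O)C2=O)c1O | target

Total step count: 12. Longest linear sequence: 11 steps (steps 1–6 and 8–12, from 1); step 7 is a one-step branch from 11.

Steps most likely to fail

Step 10. The C1 aryl anion may be intercepted before acyl transfer, by protonation from the acid or bifluoride or by methyl transfer from a ring B vinylogous ester; fluoride attack on the hindered triethylsilyl group may also be slow. Fallback: move the insertion ahead of the ring B coupling. The fallback sets out from 9, isolated by giving step 6 a neutral work-up. CsF and propanoic acid in THF at 125 °C should give, by the same known aryne–carboxylic acid insertion on a substrate that carries only ethers and an acetal, 1-[2-(benzyloxy)-3-(dimethoxymethyl)-6-hydroxy-4-methoxyphenyl]propan-1-one F1. Dilute HCl in THF then unmasks 2-(benzyloxy)-4-hydroxy-6-methoxy-3-propanoylbenzaldehyde F2. Proline/Hantzsch ester reductive alkylation of 13 with F2 comes back to the route at 20, so ring B is never exposed to fluoride and needs no enol protection.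

Step 9. The chelated C3' enol may be methylated slowly or the methyl groups may spread over the C1' and acetyl oxygens, leaving an acidic proton or an ill-defined mixture for the key step. Fallback: cap ring B by silver-mediated O-benzylation instead. The fallback sets out from 15. BnBr and Ag2O in CH2Cl2 should give 3-(benzyloxy)-4-{[5-acetyl-2,4-bis(benzyloxy)-3,3-dimethyl-6-oxocyclohexa-1,4-dien-1-yl]methyl}-5-methoxy-2-(triethylsilyl)phenyl trifluoromethanesulfonate F4. The CsF/propanoic acid insertion of step 10 then gives 2-acetyl-3,5-bis(benzyloxy)-6-{[2-(benzyloxy)-4-hydroxy-6-methoxy-3-propanoylphenyl]methyl}-4,4-dimethylcyclohexa-2,5-dien-1-one F5. One hydrogenolysis over Pd/C removes all three benzyl groups and comes back to the route at 21, with no acidic hydrolysis.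

Step 8. Condensation of the di-ortho-substituted aldehyde may be slow, so that the Hantzsch ester is used up unproductively or a second triketone adds to the arylidene. Fallback: replace the condensation–reduction by dehydrative benzylation. The fallback sets out from 10. NaBH4 in THF/MeOH at 0 °C gives 3-(benzyloxy)-4-(hydroxymethyl)-5-methoxy-2-(triethylsilyl)phenyl trifluoromethanesulfonate F3. Catalytic Bi(OTf)3 in MeNO2 with 13 ionises the 2,6-dialkoxybenzyl alcohol, and the cation alkylates C6' of the triketone (known acid-catalysed benzylation of 1,3-dicarbonyl compounds with benzylic alcohols), coming back to the route at 15.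

Further compounds
F1 | step 10 | 1-[2-(benzyloxy)-3-(dimethoxymethyl)-6-hydroxy-4-methoxyphenyl]propan-1-one | CCC(=O)c1c(O)cc(OC)c(C(OC)OC)c1OCc1ccccc1
F2 | step 10 | 2-(benzyloxy)-4-hydroxy-6-methoxy-3-propanoylbenzaldehyde | CCC(=O)c1c(O)cc(OC)c(C=O)c1OCc1ccccc1
F3 | step 8 | 3-(benzyloxy)-4-(hydroxymethyl)-5-methoxy-2-(triethylsilyl)phenyl trifluoromethanesulfonate | COc1cc(OS(=O)(=O)C(F)(F)F)c([Si](CC)(CC)CC)c(OCc2ccccc2)c1CO
F4 | step 9 | 3-(benzyloxy)-4-{[5-acetyl-2,4-bis(benzyloxy)-3,3-dimethyl-6-oxocyclohexa-1,4-dien-1-yl]methyl}-5-methoxy-2-(triethylsilyl)phenyl trifluoromethanesulfonate | CC(=O)C1=C(OCc2ccccc2)C(C)(C)C(OCc2ccccc2)=C(Cc2c(OC)cc(OS(=O)(=O)C(F)(F)F)c([Si](CC)(CC)CC)c2OCc3ccccc3)C1=O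
F5 | step 9 | 2-acetyl-3,5-bis(benzyloxy)-6-{[2-(benzyloxy)-4-hydroxy-6-methoxy-3-propanoylphenyl]methyl}-4,4-dimethylcyclohexa-2,5-dien-1-one | CCC(=O)c1c(O)cc(OC)c(CC2=C(OCc3ccccc3)C(C)(C)C(OCc3ccccc3)=C(C(C)=O)C2=O)c1OCc1ccccc1
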